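**Strategy**

- Bonds cut, in retrosynthetic order: C3–OH (enzymatic C–H hydroxylation, last step), the 3'-O acetal, the C6–CH2 bond of the prenyl group (Claisen shift from an O5 1,1-dimethylallyl ether, itself made from a propargyl ether), O1–C2 (oxa-Michael), C2–C3 as the chalcone double bond (aldol condensation), and the aryl O–C bond to the propargyl unit.
- Forward: rings A and B are bought as an acetophenone and isovanillin and joined by Claisen–Schmidt condensation; ring C closes at O1–C2 through the single free phenol; the five-carbon unit moves from O5 to C6; the acetal is removed; C3 is hydroxylated last.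
- Enabling feature: C3 of ring C is a CH2 between the C4 ketone (chelated by the 5-OH) and the aryl-bearing C2, which is the C–H that a flavanone 3-hydroxylase oxidises. The trans C2/C3 pair can therefore be set on the finished skeleton without a chemical oxidant meeting the C6 prenyl alkene or the free 5- and 3'-phenols.
- Stereochemistry: everything before the last step is achiral or racemic. The enzyme converts only the (2S)-flavanone and delivers OH to the C3 face anti to the aryl group, giving (2R,3R); C2 is renamed by the CIP rules, not inverted.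

Key step: step 8

Assumption: a recombinant flavanone 3-hydroxylase (wild type, homologue or variant found by screening) that tolerates the 6-prenyl, 7-OMe and 4'-OMe groups is available; this acceptance is the open point of the route. Racemic compounds are written without stereodescriptors.

**Route**

Step 1
Reactants: 1 2',6'-dihydroxy-4'-methoxyacetophenone; 2 3-chloro-3-methylbut-1-yne
Product: 3 1-[2-hydroxy-4-methoxy-6-(2-methylbut-3-yn-2-yloxy)phenyl]ethanone
Conditions: K2CO3, KI (cat.), CuI (cat.), acetone, 55 °C
Reagents that add atoms: none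
Why: Copper-assisted Williamson-type propargylation, in which the copper acetylide of 2 ionises to a stabilised propargylic electrophile that the phenoxide of 1 captures at oxygen; after the first etherification the remaining OH is locked in a hydrogen bond to the acetyl C=O, which should hold the reaction at the mono-ether, and no stereocenter is formed.

Step 2
Reactants: 4 isovanillin (3-hydroxy-4-methoxybenzaldehyde)
Product: 5 4-methoxy-3-(methoxymethoxy)benzaldehyde
Conditions: MOMCl, K2CO3, acetone, 0 °C to rt
Reagents that add atoms: chloromethyl methyl ether (MOMCl), COCCl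
Why: Williamson etherification of the phenoxide with the reactive alpha-chloro ether gives a base-stable acetal, so that no phenoxide deactivates the aldehyde in the hydroxide-mediated condensation; no stereocenter is formed.

Step 3
Reactants: 3 1-[2-hydroxy-4-methoxy-6-(2-methylbut-3-yn-2-yloxy)phenyl]ethanone; 5 4-methoxy-3-(methoxymethoxy)benzaldehyde
Product: 7 (E)-1-[2-hydroxy-4-methoxy-6-(2-methylbut-3-yn-2-yloxy)phenyl]-3-[4-methoxy-3-(methoxymethoxy)phenyl]prop-2-en-1-one, via aldol adduct 6 (not isolated)
Conditions: KOH (50% aq.), EtOH, 0 °C to rt; then aq. NH4Cl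
Reagents that add atoms: none
Why: Claisen–Schmidt aldol condensation, in which the enolate of methyl ketone 3 adds to the non-enolisable aldehyde 5 and adduct 6 loses water by E1cB to the conjugated (E)-enone; the carbinol center of 6 disappears on dehydration, and the tertiary propargyl ether (no propargylic hydrogen) and the acetal are inert to hydroxide.

Step 4
Reactants: 7 (E)-chalcone from step 3
Product: 8 racemic 7-methoxy-2-[4-methoxy-3-(methoxymethoxy)phenyl]-5-(2-methylbut-3-yn-2-yloxy)chroman-4-one
Conditions: NaOAc, EtOH, 78 °C
Reagents that add atoms: none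
Why: Intramolecular oxa-Michael addition (6-endo-trig) of the only free phenoxide to the enone closes ring C at O1–C2, the ortho ether twisting the aryl ketone and so favouring the flavanone side of the chalcone/flavanone equilibrium; C2 is formed racemic on purpose, because the last step selects one enantiomer, and the ether that blocks the second oxygen fixes which oxygen becomes O1.

Step 5
Reactants: 8 racemic 5-O-(1,1-dimethylpropargyl)flavanone
Product: 9 racemic 7-methoxy-2-[4-methoxy-3-(methoxymethoxy)phenyl]-5-(2-methylbut-3-en-2-yloxy)chroman-4-one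
Conditions: H2 (1 atm), 5% Pd/CaCO3 poisoned with Pb(OAc)2, quinoline, EtOAc, rt
Reagents that add atoms: none
Why: Lindlar-type semi-hydrogenation on lead-poisoned palladium stops at the alkene because the terminal alkyne binds far more strongly than the vinyl group it gives; the aryl ketone, acetal and aryl ethers are not reduced and C2 is untouched.

Step 6
Reactants: 9 racemic 5-O-(1,1-dimethylallyl)flavanone
Product: 11 racemic 5-hydroxy-7-methoxy-2-[4-methoxy-3-(methoxymethoxy)phenyl]-6-(3-methylbut-2-enyl)chroman-4-one, via ortho-dienone 10 (not isolated)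
Conditions: PhNEt2, 130 °C, Ar
Reagents that add atoms: none
Why: Aromatic Claisen rearrangement, a [3,3] shift through a chair transition state that delivers the allyl terminus to C6, the only ortho carbon of O5 bearing hydrogen (C4a is quaternary), after which dienone 10 tautomerises to the phenol held by a hydrogen bond to the C4 carbonyl; the allylic transposition turns the branched ether into the linear prenyl group, and the amine solvent keeps acid away from the new prenyl phenol.

Step 7
Reactants: 11 racemic 5-hydroxy-6-prenylflavanone 3'-O-methoxymethyl ether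
Product: 12 racemic 5-hydroxy-2-(3-hydroxy-4-methoxyphenyl)-7-methoxy-6-(3-methylbut-2-enyl)chroman-4-one
Conditions: HCl (1 M in MeOH), 40 °C
Reagents that add atoms: none
Why: Acid-catalysed acetal exchange (methanolysis of the methoxymethyl ether) frees the 3'-phenol; the prenyl alkene should survive because the neighbouring 5-OH is tied up by the C4 carbonyl and O7 is methylated, this deprotection being routine for prenylated flavanones, and C2 stays racemic.

Step 8
Reactants: 12 racemic 5,3'-dihydroxy-7,4'-dimethoxy-6-prenylflavanone
Product: 13 (2R,3R)-3,5-dihydroxy-2-(3-hydroxy-4-methoxyphenyl)-7-methoxy-6-(3-methylbut-2-enyl)chroman-4-one (CNP0146895.1)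
Conditions: flavanone 3-hydroxylase (recombinant, a panel hit that gives (2R,3R)-13), FeSO4 (cat.), disodium 2-oxoglutarate, sodium ascorbate, catalase, air, Tris-HCl pH 7.5, 5% DMSO, 30 °C
Reagents that add atoms: dioxygen, O=O
Why: The enzyme-bound divalent iron binds 2-oxoglutarate and O2, oxidative decarboxylation gives succinate, CO2 and a tetravalent iron-oxo species, this abstracts the C3 hydrogen trans to the C2 aryl group of the bound (2S)-flavanone, and hydroxyl rebound to the same face of the C3 radical forms the C3–O bond with retention. The closest known reaction type is the flavanone 3-hydroxylase conversion of (2S)-naringenin and (2S)-eriodictyol into the (2R,3R)-dihydroflavonols, applied here to a 6-prenyl 7-O-methyl flavanone. No ring is closed, ring C being already in place. C3 is set as R by the active site, which presents only the C3 face anti to ring B to the iron-oxo, and C2 is set by enantiomer selection: only the (2S) half of racemic 12 is turned over, its C2 unchanged in space and named R in the product only because the new C3 oxygen raises the CIP rank of C3 above the aryl carbon. The step needs enantiomer, site (C3–H over the benzylic C2–H and the allylic prenyl C–H) and face selectivity, all expected from binding of the 5-OH/C4=O chelate and the 2-arylchromanone core above the metal, with the prenyl and 7-OMe groups at the far edge of ring A. The untouched (2R)-flavanone is less polar and is removed by chromatography, and the neutral aqueous medium spares the prenyl alkene, the free phenols and the base-sensitive product.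

**Compound list**

1 | 2',6'-dihydroxy-4'-methoxyacetophenone | CC(=O)c1c(O)cc(OC)cc1O | starting material
2 | 3-chloro-3-methylbut-1-yne | CC(C)(Cl)C#C | starting material
3 | 1-[2-hydroxy-4-methoxy-6-(2-methylbut-3-yn-2-yloxy)phenyl]ethanone | CC(=O)c1c(O)cc(OC)cc1OC(C)(C)C#C | intermediate
4 | isovanillin (3-hydroxy-4-methoxybenzaldehyde) | COc1ccc(C=O)cc1O | starting material
5 | 4-methoxy-3-(methoxymethoxy)benzaldehyde | COc1ccc(C=O)cc1OCOC | intermediate
6 | racemic aldol adduct, 3-hydroxy-1-[2-hydroxy-4-methoxy-6-(2-methylbut-3-yn-2-yloxy)phenyl]-3-[4-methoxy-3-(methoxymethoxy)phenyl]propan-1-one (not isolated) | COc1ccc(C(O)CC(=O)c2c(O)cc(OC)cc2OC(C)(C)C#C)cc1OCOC | intermediate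
7 | (E)-1-[2-hydroxy-4-methoxy-6-(2-methylbut-3-yn-2-yloxy)phenyl]-3-[4-methoxy-3-(methoxymethoxy)phenyl]prop-2-en-1-one | COc1ccc(/C=C/C(=O)c2c(O)cc(OC)cc2OC(C)(C)C#C)cc1OCOC | intermediate
8 | racemic 7-methoxy-2-[4-methoxy-3-(methoxymethoxy)phenyl]-5-(2-methylbut-3-yn-2-yloxy)chroman-4-one | COc1ccc(C2CC(=O)c3c(OC(C)(C)C#C)cc(OC)cc3O2)cc1OCOC | intermediate
9 | racemic 7-methoxy-2-[4-methoxy-3-(methoxymethoxy)phenyl]-5-(2-methylbut-3-en-2-yloxy)chroman-4-one | COc1ccc(C2CC(=O)c3c(OC(C)(C)C=C)cc(OC)cc3O2)cc1OCOC | intermediate
10 | ortho-dienone, 7-methoxy-2-[4-methoxy-3-(methoxymethoxy)phenyl]-6-(3-methylbut-2-enyl)-2,3-dihydrochromene-4,5(6H)-dione, mixture of diastereomers (not isolated) | COc1ccc(C2CC(=O)C3=C(O2)C=C(OC)C(CC=C(C)C)C3=O)cc1OCOC | intermediate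
11 | racemic 5-hydroxy-7-methoxy-2-[4-methoxy-3-(methoxymethoxy)phenyl]-6-(3-methylbut-2-enyl)chroman-4-one | COc1ccc(C2CC(=O)c3c(O)c(CC=C(C)C)c(OC)cc3O2)cc1OCOC | intermediate
12 | racemic 5-hydroxy-2-(3-hydroxy-4-methoxyphenyl)-7-methoxy-6-(3-methylbut-2-enyl)chroman-4-one | COc1ccc(C2CC(=O)c3c(O)c(CC=C(C)C)c(OC)cc3O2)cc1O | intermediate
13 | (2R,3R)-3,5-dihydroxy-2-(3-hydroxy-4-methoxyphenyl)-7-methoxy-6-(3-methylbut-2-enyl)chroman-4-one (CNP0146895.1) | COc1ccc([C@H]2Oc3cc(OC)c(CC=C(C)C)c(O)c3C(=O)[C@@H]2O)cc1O | target

**Step count**

Total step count: 8. Longest linear sequence: 7 steps (1 to 13 through steps 1, 3, 4, 5, 6, 7, 8; the branch from 4 is equally long through steps 2, 3 to 8).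

**Steps most likely to fail**

1. Step 8. The enzyme may not bind or turn over a flavanone carrying the C6 prenyl, 7-OMe and 4'-OMe groups. It may also decarboxylate 2-oxoglutarate without hydroxylating, or desaturate the product further to the flavonol. Conversion is in any case limited to the (2S) half of 12 unless the remaining enantiomer racemises by reversible ring opening in the buffer.

   Fallback: a chemical route by asymmetric chalcone epoxidation, setting out from ketone 3 and aldehyde 5 and returning at target 13. The free phenol of 3 would be capped (NaH, MOMCl, DMF, 0 °C) to give 1-[4-methoxy-2-(methoxymethoxy)-6-(2-methylbut-3-yn-2-yloxy)phenyl]ethanone F1, which cannot cyclise after condensation. Claisen–Schmidt condensation of F1 with 5 (KOH, EtOH) should give the fully protected (E)-chalcone F2. Juliá–Colonna epoxidation (poly-L-leucine, urea–H2O2, DBU, THF) is a nucleophilic epoxidation that touches only the enone and not the alkyne, and should give the (2R,3S)-epoxy ketone F3. HCl in MeOH would remove both methoxymethyl groups; the liberated 2'-phenol then opens the epoxide at the benzylic carbon with inversion, while the 6'-ether still dictates which oxygen closes ring C. This should give (2R,3R)-3-hydroxy-2-(3-hydroxy-4-methoxyphenyl)-7-methoxy-5-(2-methylbut-3-yn-2-yloxy)chroman-4-one F4. Semi-hydrogenation as in step 5 would give the (2R,3R)-5-O-(1,1-dimethylallyl) dihydroflavonol F5, and Claisen rearrangement in degassed xylene at 130 °C would deliver 13 directly.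

2. Step 1. Etherification of the hydrogen-bonded phenol with the tertiary propargylic chloride may be sluggish or unselective: elimination of 2 to the enyne, bis-etherification, or C-alkylation of the electron-rich ring.

   Fallback: install the 1,1-dimethylallyl ether directly by Tsuji–Trost O-allylation, setting out from 1 and returning at flavanone 9; this also bypasses step 5. 2-Methylbut-3-en-2-ol would be converted (n-BuLi, Boc2O, THF) into tert-butyl 2-methylbut-3-en-2-yl carbonate F6. Reaction of 1 with F6 under Pd(PPh3)4 catalysis (zerovalent palladium, THF, 0 °C) should give 1-[2-hydroxy-4-methoxy-6-(2-methylbut-3-en-2-yloxy)phenyl]ethanone F7, the phenoxide attacking the more substituted terminus of the pi-allyl complex. Condensation of F7 with 5 (KOH, EtOH) would give the (E)-chalcone F8, and ring closure with NaOAc in EtOH at 60 °C would give 9.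

3. Step 7. During acetal cleavage the acid may add the 5-OH across the prenyl double bond (chroman formation) or add methanol or HCl to the alkene.

   Fallback: remove the acetal before the prenyl group exists, setting out from flavanone 8 and returning at 12. Methanolic HCl on 8 should give racemic 2-(3-hydroxy-4-methoxyphenyl)-7-methoxy-5-(2-methylbut-3-yn-2-yloxy)chroman-4-one F9, the tertiary propargyl aryl ether being much less prone to ionise than the allyl ether. Semi-hydrogenation as in step 5 would give racemic 2-(3-hydroxy-4-methoxyphenyl)-7-methoxy-5-(2-methylbut-3-en-2-yloxy)chroman-4-one F10, and the Claisen rearrangement of step 6 would then give 12 with no acid step after the prenyl phenol is formed.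

**Further compounds**

F1 | step 8 | 1-[4-methoxy-2-(methoxymethoxy)-6-(2-methylbut-3-yn-2-yloxy)phenyl]ethanone | CC(=O)c1c(OCOC)cc(OC)cc1OC(C)(C)C#C
F2 | step 8 | (E)-1-[4-methoxy-2-(methoxymethoxy)-6-(2-methylbut-3-yn-2-yloxy)phenyl]-3-[4-methoxy-3-(methoxymethoxy)phenyl]prop-2-en-1-one | COc1ccc(/C=C/C(=O)c2c(OCOC)cc(OC)cc2OC(C)(C)C#C)cc1OCOC
F3 | step 8 | [(2R,3S)-3-[4-methoxy-3-(methoxymethoxy)phenyl]oxiran-2-yl][4-methoxy-2-(methoxymethoxy)-6-(2-methylbut-3-yn-2-yloxy)phenyl]methanone | COc1ccc([C@@H]2O[C@H]2C(=O)c3c(OCOC)cc(OC)cc3OC(C)(C)C#C)cc1OCOC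
F4 | step 8 | (2R,3R)-3-hydroxy-2-(3-hydroxy-4-methoxyphenyl)-7-methoxy-5-(2-methylbut-3-yn-2-yloxy)chroman-4-one | COc1ccc([C@H]2Oc3cc(OC)cc(OC(C)(C)C#C)c3C(=O)[C@@H]2O)cc1O
F5 | step 8 | (2R,3R)-3-hydroxy-2-(3-hydroxy-4-methoxyphenyl)-7-methoxy-5-(2-methylbut-3-en-2-yloxy)chroman-4-one | COc1ccc([C@H]2Oc3cc(OC)cc(OC(C)(C)C=C)c3C(=O)[C@@H]2O)cc1O
F6 | step 1 | tert-butyl 2-methylbut-3-en-2-yl carbonate | CC(C)(C)OC(=O)OC(C)(C)C=C
F7 | step 1 | 1-[2-hydroxy-4-methoxy-6-(2-methylbut-3-en-2-yloxy)phenyl]ethanone | CC(=O)c1c(O)cc(OC)cc1OC(C)(C)C=C
F8 | step 1 | (E)-1-[2-hydroxy-4-methoxy-6-(2-methylbut-3-en-2-yloxy)phenyl]-3-[4-methoxy-3-(methoxymethoxy)phenyl]prop-2-en-1-one | COc1ccc(/C=C/C(=O)c2c(O)cc(OC)cc2OC(C)(C)C=C)cc1OCOC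
F9 | step 7 | racemic 2-(3-hydroxy-4-methoxyphenyl)-7-methoxy-5-(2-methylbut-3-yn-2-yloxy)chroman-4-one | COc1ccc(C2CC(=O)c3c(OC(C)(C)C#C)cc(OC)cc3O2)cc1O
F10 | step 7 | racemic 2-(3-hydroxy-4-methoxyphenyl)-7-methoxy-5-(2-methylbut-3-en-2-yloxy)chroman-4-one | COc1ccc(C2CC(=O)c3c(OC(C)(C)C=C)cc(OC)cc3O2)cc1O
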